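How much of the substrate has become product after 14 min in the noon run, and how strongly does the starting rate follow the free catalyst?

| setting | summer | midnight | noon |
|---|---|---|---|
| substrate | 300 mM | 300 mM | 300 mM |
| partner | 750 mM | 750 mM | 750 mM |
| free catalyst | 6.00 mM | 9.00 mM | 6.00 mM |
| time |  |  | 14 min |

| run | time / min | [product] / mM |
|---|---|---|
| summer run | 0.60 | 21.9 |
| summer run | 1.2 | 44.8 |
| summer run | 1.8 | 73.3 |
| summer run | 2.4 | 99.9 |
| summer run | 3.0 | 121.6 |
| summer run | 3.6 | 145.4 |
| summer run | 4.2 | 166.6 |
| summer run | 4.8 | 184.0 |
| midnight run | 0.60 | 33.4 |
| midnight run | 1.2 | 69.1 |
| midnight run | 1.8 | 105.9 |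
| midnight run | 2.4 | 130.4 |
| midnight run | 3.0 | 162.9 |
| midnight run | 3.6 | 190.7 |
| midnight run | 4.2 | 207.1 |
| midnight run | 4.8 | 229.3 |

(standard deviation of a reading: 2 mM)

- the exponent of [free catalyst] in the starting rate at the charge of the summer run (at the point where two percent of the substrate have become product)
- product in the noon run at 14 min, as a share of the substrate charged

- Overall: substrate + partner -> product, with free catalyst as catalyst.
- Constant volume, constant temperature.
- Bound and free are read together.
- "The second partner" is partner.
- An order is taken over about fifteen percent of the charge, up and down.

The noon flask has the charge of the summer run, so I read the summer run for it. Substrate is the limiting reagent, 300 mM against 750 mM of partner. Up to 1.8 min the midnight run averages 58.8 mM min⁻¹ against 40.7 mM min⁻¹ in the summer run, with 9.00 mM of free catalyst against 6.00 mM, so I read a rough exponent of 0.907.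

My bench rule is a straight line: charge over early rate gives the finish, here 7.37 min, earlier than 14 min. The summer run supports it for a while. Going from 1.8 min to 3.6 min multiplies the product by 1.98; a straight line gives 2, and a rate proportional to substrate gives 1.76. But that border lies at the readings, and the question lies beyond them, in the last few percent.

So I compute only the correction, the substrate still unturned. Over the last readings of the summer run, the rate is 32.2 mM min⁻¹ with 135 mM unturned, a reading of 0.238 min⁻¹. This rate per unturned substrate is my tail constant. Letting the 116 mM at the last reading decay with it until 14 min leaves 13.0 mM, so I expect product at 95.7%. Early on the same constant reads 0.136 min⁻¹, lower than over the last readings, so I lean a little above my figure.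

The forecast gives an exponent of 0.95, higher than my reading, and 90% of product, lower than my figure: “Without catalyst loss conversion would be nearly complete, so I expect about 90%.” The flask gives 0.96 and 98.0%.

    free catalyst + substrate → catalyst-substrate complex (38.16 M⁻¹ min⁻¹)
    catalyst-substrate complex + partner → loaded catalyst (274.8 M⁻¹ min⁻¹)
    loaded catalyst → product + free catalyst (28.14 min⁻¹)
    substrate + partner + product → 2 product (0.8940 M⁻² min⁻¹)
    free catalyst + substrate ⇌ idle catalyst-substrate complex, settled at all times (1.100 M⁻¹)

The noon run leaves 6.06 mM of substrate, less than my 13.0 mM. Product itself helps turn substrate in the step substrate + partner + product -> 2 product, and because of that step the noon run ends at 98.0% instead of the 91.3% it gives without the step. Averaged over 14 min, the tail constant of the noon run is 0.279 min⁻¹ with the step and 0.175 min⁻¹ without it, a gain of 0.104 min⁻¹.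

All runs were computed for an exercise; noise was put on by code.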